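The data are calculated for an exercise; scatter was added.

Time is what I have to reckon with: north-west stops at 30 min, south at 60 min, and the question is how far each gets towards what its charges allow.

| setting | beta | theta | north-west | south |
|---|---|---|---|---|
| starting material | 42 mM | 42 mM | 42 mM | 42 mM |
| reagent | 0.81 equiv | 3.8 equiv | 1.10 equiv | 4.40 equiv |
| protic impurity | 4.2 mM | 4.2 mM | 4.20 mM | 4.20 mM |
| free catalyst | 0.36 mol% | 0.36 mol% | 0.36 mol% | 0.36 mol% |
| remark | run made earlier | run made earlier |  |  |
| time |  |  | 30 min | 60 min |

| run | time / min | target / % |
|---|---|---|
| beta | 1.00 | 1.8 |
| beta | 3.00 | 5.0 |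
| beta | 5.00 | 7.5 |
| beta | 8.00 | 11.5 |
| beta | 12.0 | 16.1 |
| beta | 15.0 | 20.4 |
| theta | 1.00 | 0.1 |
| theta | 3.00 | 3.0 |
| theta | 5.00 | 4.8 |
| theta | 8.00 | 9.0 |
| theta | 12.0 | 13.1 |
| theta | 15.0 | 16.3 |

(standard deviation of a reading: 0.5 percentage points)

* which of the two ends with the higher amount of target, in percent of the starting material charged ("neither" if they lie within 2 percentage points) (north-west / south / neither)
* target at the end, in percent of the starting material charged, north-west
* target at the end, in percent of the starting material charged, south



I write the balance first, assuming one reagent and one starting material per target, and that each protic impurity destroys one starting material. The ceiling on target is then 90.0% of the charge. Reagent at 1.10 equiv in north-west stands above that, and 4.40 equiv in south further still, so starting material is the limiting reagent in both.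

Now the ladder. Beta's slope is 0.0136 min⁻¹ of the charge, as read, so one pass of the catalyst loading takes 0.265 min. I set aside theta's first reading, 0.1% at 1.00 min, as a single low point under a scatter of 0.5 percentage points, not as a delay. Theta's slope between 3.00 min and 15.0 min is 0.0111 min⁻¹. Reagent rose 4.69-fold between the runs, but the slope fell only 1.23-fold, so I give each flask the slope of its nearest run.

The top rung is the spend time, the ceiling divided by the early slope: 66.2 min for north-west and 81.2 min for south. Both flasks stop short of it,  so time still counts in each. A straight line gives an upper figure, 40.8% and 66.5%. A first-order approach to the ceiling gives a lower one, 32.8% and 47.0%. South's lower figure stands above north-west's upper one, so I commit to south.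

The forecast also says south, with 38% and 59%: “South ends higher, simply because it runs twice as long”.

The simulation gives south, with north-west at 39.0% and south at 56.8%, each between my two figures.

    reagent + free catalyst ⇌ catalyst intermediate A (K = 17.0 M⁻¹, k = 570 M⁻¹ min⁻¹)
    catalyst intermediate A ⇌ catalyst intermediate B (K = 0.520, k = 63.0 min⁻¹)
    starting material + catalyst intermediate B → catalyst intermediate C (k = 7100 M⁻¹ min⁻¹)
    catalyst intermediate C ⇌ catalyst intermediate D (K = 57.0, k = 21.0 min⁻¹)
    catalyst intermediate D ⇌ free catalyst + target (K = 0.0240 M, k = 42.0 min⁻¹)
    free catalyst ⇌ dormant form (K = 24.0, k = 0.00360 min⁻¹)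
    starting material + protic impurity → quenched substrate (k = 13.0 M⁻¹ min⁻¹)
    reagent + catalyst intermediate A ⇌ idle complex, settled at all times (K = 52.0 M⁻¹)

North-west used 0.453 of its spend time and reached 0.433 of its ceiling. The neighbour flask is north-west left until 80 min, which passes the spend time, so the straight line stops at the ceiling of 90.0%, while the first-order figure is 63.1%. That flask holds 71.4% of target, with 10.0% as quenched substrate and 18.4% still as starting material.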